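**Plan**
- Retrosynthesis: cut the O15 ester, then the C12–O8 lactone bond (back to a C12 PMB ether and a free C8 hydroxyl), then ring bond C9–C10 together with C1–H, then C5–C6, C7–C8 and C3–C4.
- Enabling feature: in the ten-membered carbocycle C1–C10, carbinol C8, methylene C9 and the methyl-bearing alkene carbon C10 (with hydrogen on C1) form a homoallylic alcohol. This is the pattern left by a hydrometalative union of a methyl-capped C1≡C10 alkyne with a C8–C9 terminal epoxide.
- Forward: a (Z)-iodoalkene (C1–C5, C10, C14, C15) is joined at C5–C6 to a Weinreb amide (C6–C9, C11–C13). The acyclic ynyl epoxide is closed to the ten-membered ring, then the five-membered lactone ring is formed and the side-chain ester is attached last.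
- Stereochemistry: C7 and C8 come from an Evans syn aldol with the (4R)-benzyloxazolidinone; C6 from a hydroxyl-directed 1,3-syn reduction. The C4 alkene comes from anti-carbomagnesiation/iodination, the C1(10) alkene from syn addition across the alkyne, and the side-chain alkene from a thermodynamic acetate transposition.

Key step: step 12

Assumption: germacrane numbering is used for every intermediate (ring C1–C10, C14 on C10, C15 on C4, C11/C12/C13 on C7, O8 in the lactone), and anhydrous chloroacetaldehyde is taken as available by distillation of the commercial aqueous solution.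

**Route**

Step 1
Reactants: 1 prop-2-yn-1-ol; 2 5-bromopent-2-yne
Product: 5 (2Z)-3-iodo-2-(pent-3-yn-1-yl)prop-2-en-1-ol, via pent-3-yn-1-ylmagnesium bromide 3 (not isolated), via alkenylmagnesium alkoxide 4 (not isolated)
Conditions: 2 (2.5 equiv), Mg, THF, rt; then 1, CuI (10 mol%), Et2O–THF, −10 °C → rt; then I2, −78 → 0 °C; aq. NH4Cl
Reagents that add atoms: iodine, II
Why: Copper-catalysed anti-carbomagnesiation of the propargylic magnesium alkoxide puts the pentynyl group on C4 and magnesium on C5 in a five-membered chelate, and iodinolysis with retention should give the (Z)-iodoalkene with C15H2O cis to iodine, the internal alkyne of the Grignard reagent having no directing alkoxide.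

Step 2
Reactants: 5 (2Z)-3-iodo-2-(pent-3-yn-1-yl)prop-2-en-1-ol
Product: 6 tert-butyl{[(2Z)-3-iodo-2-(pent-3-yn-1-yl)prop-2-en-1-yl]oxy}dimethylsilane
Conditions: TBSCl, imidazole, CH2Cl2, 0 °C → rt
Reagents that add atoms: tert-butyldimethylsilyl chloride, CC(C)(C)[Si](C)(C)Cl
Why: Routine silylation of a primary allylic alcohol, which masks O15 for the organolithium and nickel steps.

Step 3
Reactants: 7 3-chloro-2-(chloromethyl)prop-1-ene; 8 (4-methoxyphenyl)methanol
Product: 9 1-({[2-(chloromethyl)prop-2-en-1-yl]oxy}methyl)-4-methoxybenzene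
Conditions: 8, NaH, THF/DMF, 0 °C; added to 7 (3 equiv), Bu4NI (cat.), 0 °C → rt
Reagents that add atoms: none
Why: Williamson etherification in which an excess of the symmetrical dichloride should hold the reaction at mono-substitution.

Step 4
Reactants: 9 1-({[2-(chloromethyl)prop-2-en-1-yl]oxy}methyl)-4-methoxybenzene
Product: 11 3-{[(4-methoxybenzyl)oxy]methyl}but-3-enoic acid, via allylic Grignard reagent 10 (not isolated)
Conditions: Mg (activated), THF, −10 °C, slow addition; then CO2, −40 °C → rt; cold 1 M HCl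
Reagents that add atoms: carbon dioxide, O=C=O
Why: Carboxylation of an allylic Grignard reagent whose two allyl termini are equivalent, so either mode of attack should give the same β,γ-unsaturated acid with the C11=C13 methylidene in place.

Step 5
Reactants: 11 3-{[(4-methoxybenzyl)oxy]methyl}but-3-enoic acid; 12 (4R)-4-benzyl-1,3-oxazolidin-2-one
Product: 14 (4R)-4-benzyl-3-(3-{[(4-methoxybenzyl)oxy]methyl}but-3-enoyl)-1,3-oxazolidin-2-one, via mixed pivalic anhydride 13 (not isolated)
Conditions: PivCl, Et3N, THF, −20 °C; then 12, LiCl, −20 °C → rt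
Reagents that add atoms: none
Why: LiCl-assisted N-acylation of the oxazolidinone through the mixed anhydride, run cold so that the β,γ-alkene should not move into conjugation.

Step 6
Reactants: 14 (4R)-4-benzyl-3-(3-{[(4-methoxybenzyl)oxy]methyl}but-3-enoyl)-1,3-oxazolidin-2-one; 15 chloroacetaldehyde
Product: 18 (4R)-4-benzyl-3-[(2R,3R)-4-chloro-3-hydroxy-2-{3-[(4-methoxybenzyl)oxy]prop-1-en-2-yl}butanoyl]-1,3-oxazolidin-2-one, via dibutylboron enolate 16 (not isolated), via dibutylboron aldolate 17 (not isolated)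
Conditions: Bu2BOTf, i-Pr2NEt, CH2Cl2, −78 → 0 °C; 15 (anhydrous, freshly distilled), −78 → 0 °C; pH 7 buffer, MeOH, H2O2, 0 °C
Reagents that add atoms: none
Why: Evans syn aldol in which the (Z)-boron enolate reacts at its α-carbon C7 through a closed Zimmerman–Traxler chair on the face away from the benzyl group of the (4R)-auxiliary, which should set (7R,8R) with the C11 substituent and the C8 hydroxyl syn.

Step 7
Reactants: 18 (4R)-4-benzyl-3-[(2R,3R)-4-chloro-3-hydroxy-2-{3-[(4-methoxybenzyl)oxy]prop-1-en-2-yl}butanoyl]-1,3-oxazolidin-2-one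
Product: 19 (2R,3R)-4-chloro-3-hydroxy-N-methoxy-2-{3-[(4-methoxybenzyl)oxy]prop-1-en-2-yl}-N-methylbutanamide
Conditions: MeNHOMe·HCl, AlMe3, CH2Cl2, −20 → 0 °C; aq. potassium sodium tartrate
Reagents that add atoms: N,O-dimethylhydroxylamine hydrochloride, CNOC.Cl
Why: Aluminium amide transamidation of the imide, assisted by the free β-hydroxyl, should give the Weinreb amide without epimerising C7 and return the auxiliary.

Step 8
Reactants: 6 tert-butyl{[(2Z)-3-iodo-2-(pent-3-yn-1-yl)prop-2-en-1-yl]oxy}dimethylsilane; 19 (2R,3R)-4-chloro-3-hydroxy-N-methoxy-2-{3-[(4-methoxybenzyl)oxy]prop-1-en-2-yl}-N-methylbutanamide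
Product: 22 (2R,3R,5Z)-6-({[tert-butyl(dimethyl)silyl]oxy}methyl)-1-chloro-2-hydroxy-3-{3-[(4-methoxybenzyl)oxy]prop-1-en-2-yl}undec-5-en-9-yn-4-one, via alkenyllithium 20 (not isolated), via chloromagnesium alkoxide 21 (not isolated)
Conditions: 6, t-BuLi (2 equiv), Et2O, −78 °C; 19, i-PrMgCl (1 equiv), THF, −78 °C; combined, −78 → −40 °C; aq. NH4Cl
Reagents that add atoms: none
Why: Iodine–lithium exchange with retention of alkene geometry followed by Weinreb ketone synthesis forms C5–C6; prior conversion of the C8 hydroxyl into its magnesium alkoxide spares the alkenyllithium, and the ketone is released only on work-up, which should protect C7 and the chlorohydrin.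

Step 9
Reactants: 22 (2R,3R,5Z)-6-({[tert-butyl(dimethyl)silyl]oxy}methyl)-1-chloro-2-hydroxy-3-{3-[(4-methoxybenzyl)oxy]prop-1-en-2-yl}undec-5-en-9-yn-4-one
Product: 24 (2R,3S,4R,5Z)-6-({[tert-butyl(dimethyl)silyl]oxy}methyl)-1-chloro-3-{3-[(4-methoxybenzyl)oxy]prop-1-en-2-yl}undec-5-en-9-yne-2,4-diol, via diethylboron chelate 23 (not isolated)
Conditions: Et2BOMe, THF/MeOH (4:1), −78 °C; NaBH4, −78 °C; AcOH, then MeOH azeotrope
Reagents that add atoms: none
Why: Narasaka–Prasad reduction in which external hydride attacks the six-membered boron chelate of the β-hydroxy ketone axially, so the new C6 hydroxyl should arise syn to the C8 hydroxyl (6R) by carbonyl reduction of the β,β-disubstituted enone.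

Step 10
Reactants: 24 (2R,3S,4R,5Z)-6-({[tert-butyl(dimethyl)silyl]oxy}methyl)-1-chloro-3-{3-[(4-methoxybenzyl)oxy]prop-1-en-2-yl}undec-5-en-9-yne-2,4-diol
Product: 25 (4Z,6R,7S,8R)-15-(tert-butyldimethylsilyloxy)-8,9-epoxy-12-(4-methoxybenzyloxy)-9,10-secogermacra-4,11(13)-dien-1(10)-yn-6-ol
Conditions: K2CO3, MeOH, 0 °C → rt
Reagents that add atoms: none
Why: Intramolecular Williamson closure (3-exo-tet) in which the vicinal C8 alkoxide displaces chloride at C9 without touching the C8 stereocentre and should outpace five-membered ether formation from O6.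

Step 11
Reactants: 25 (4Z,6R,7S,8R)-15-(tert-butyldimethylsilyloxy)-8,9-epoxy-12-(4-methoxybenzyloxy)-9,10-secogermacra-4,11(13)-dien-1(10)-yn-6-ol
Product: 26 (4Z,6R,7R,8R)-6,15-bis(tert-butyldimethylsilyloxy)-8,9-epoxy-12-(4-methoxybenzyloxy)-9,10-secogermacra-4,11(13)-dien-1(10)-yne
Conditions: TBSOTf, 2,6-lutidine, CH2Cl2, −78 °C
Reagents that add atoms: tert-butyldimethylsilyl trifluoromethanesulfonate, CC(C)(C)[Si](C)(C)OS(=O)(=O)C(F)(F)F
Why: Silyl triflate silylation of the hindered secondary allylic alcohol, buffered and cold so that the epoxide should survive.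

Step 12
Reactants: 26 (4Z,6R,7R,8R)-6,15-bis(tert-butyldimethylsilyloxy)-8,9-epoxy-12-(4-methoxybenzyloxy)-9,10-secogermacra-4,11(13)-dien-1(10)-yne
Product: 29 (1(10)E,4Z,6R,7R,8S)-6,15-bis(tert-butyldimethylsilyloxy)-12-(4-methoxybenzyloxy)germacra-1(10),4,11(13)-trien-8-ol, via oxanickelacycle 27 (not isolated), via O8-diethylboryl ether 28 (not isolated)
Conditions: Ni(cod)2 (20 mol%), PBu3 (40 mol%), Et3B (3 equiv), toluene, 0.005 M, slow addition of 26, rt → 50 °C; aq. NaHCO3
Reagents that add atoms: none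
Why: Proposed new method: zerovalent nickel carrying PBu3 should bind the C1≡C10 alkyne and open the monosubstituted epoxide at its CH2 carbon C9, giving oxanickelacycle 27 of divalent nickel with C9 bonded to C10 and nickel bonded to C1 and O8; ethyl transfer from Et3B (forming the O8–B bond of 28), β-hydride elimination of ethene and C1–H reductive elimination then return zerovalent nickel and place hydrogen cis to C9. The closest known reactions are the nickel-catalysed reductive coupling of alkynes with terminal epoxides, shown between two molecules and for five- and six-membered rings, and the nickel-catalysed alkyne–aldehyde reductive macrocyclisation; a ten-membered carbocycle has not been closed in this way. The ring closes in the endo mode at both partners (endo-dig at the alkyne, so C1 and C10 both lie in the ring, and endo opening of the epoxide at C9) through a bicyclic intermediate that already has the trans-cyclodecene shape of the germacradiene. No stereocentre is created: C8 keeps its configuration because its C–O bond is never broken, and only the (E) geometry of the C1(10) alkene is set, by the syn addition. The step needs C9–C10 rather than C9–C1 bonding and cyclisation rather than oligomerisation; the small methyl cap on C10 against the tether on C1, the strain of the alternative nine-membered exocyclic mode, and slow addition at high dilution should secure both. Silyl and PMB ethers are inert to the reagents, and the only hydroxyl set free is the one that later lactonises.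

Step 13
Reactants: 29 (1(10)E,4Z,6R,7R,8S)-6,15-bis(tert-butyldimethylsilyloxy)-12-(4-methoxybenzyloxy)germacra-1(10),4,11(13)-trien-8-ol
Product: 30 (1(10)E,4Z,6R,7R,8S)-6,15-bis(tert-butyldimethylsilyloxy)germacra-1(10),4,11(13)-triene-8,12-diol
Conditions: DDQ, CH2Cl2/pH 7 buffer, 0 °C
Reagents that add atoms: none
Why: Oxidative cleavage of the PMB ether through its benzylic oxocarbenium ion should free O12 while silyl ethers and the isolated alkenes stay intact.

Step 14
Reactants: 30 (1(10)E,4Z,6R,7R,8S)-6,15-bis(tert-butyldimethylsilyloxy)germacra-1(10),4,11(13)-triene-8,12-diol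
Product: 33 (1(10)E,4Z,6R,7R,8S)-6,15-bis(tert-butyldimethylsilyloxy)germacra-1(10),4,11(13)-trien-12,8-olide, via hydroxy enal 31 (not isolated), via lactol 32 (not isolated)
Conditions: MnO2 (activated, excess), CH2Cl2, rt
Reagents that add atoms: none
Why: Oxidative lactonisation in which MnO2 oxidises only the allylic C12 alcohol to the enal, O8 adds to C12 (5-exo-trig) to form the lactol and this is oxidised on to the trans-fused α-methylene lactone with C7 and C8 untouched.

Step 15
Reactants: 33 (1(10)E,4Z,6R,7R,8S)-6,15-bis(tert-butyldimethylsilyloxy)germacra-1(10),4,11(13)-trien-12,8-olide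
Product: 34 (1(10)E,4Z,6R,7S,8S)-6,15-dihydroxygermacra-1(10),4,11(13)-trien-12,8-olide
Conditions: HF·pyridine, pyridine, THF, 0 °C → rt
Reagents that add atoms: none
Why: Fluoride cleavage of both silyl ethers under pyridine buffering, which should avoid acid-induced transannular cyclisation of the germacradiene and base-induced migration of the lactone to O6.

Step 16
Reactants: 35 tert-butyl prop-2-enoate; 36 acetaldehyde
Product: 37 tert-butyl 3-hydroxy-2-methylidenebutanoate (racemic)
Conditions: DABCO (20 mol%), neat, rt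
Reagents that add atoms: none
Why: Morita–Baylis–Hillman reaction, the racemic carbinol centre being removed again in step 18.

Step 17
Reactants: 37 tert-butyl 3-hydroxy-2-methylidenebutanoate
Product: 38 tert-butyl 3-acetoxy-2-methylidenebutanoate (racemic)
Conditions: Ac2O, Et3N, DMAP (cat.), CH2Cl2, 0 °C
Reagents that add atoms: acetic anhydride, CC(=O)OC(C)=O
Why: Routine O-acetylation of the secondary allylic alcohol.

Step 18
Reactants: 38 tert-butyl 3-acetoxy-2-methylidenebutanoate
Product: 39 tert-butyl (2E)-2-(acetoxymethyl)but-2-enoate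
Conditions: DABCO (20 mol%), THF, reflux
Reagents that add atoms: none
Why: Amine-catalysed 1,3-transposition of the allylic acetate (SN2′ addition of DABCO, then acetate return) should lead to the thermodynamically favoured trisubstituted enoate with the methyl group trans to the ester, (E).

Step 19
Reactants: 39 tert-butyl (2E)-2-(acetoxymethyl)but-2-enoate
Product: 40 (2E)-2-(acetoxymethyl)but-2-enoic acid
Conditions: TFA, CH2Cl2, 0 °C → rt
Reagents that add atoms: none
Why: Acidolysis of the tert-butyl ester with loss of 2-methylpropene should leave the primary acetate and the alkene geometry intact.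

Step 20
Reactants: 34 (1(10)E,4Z,6R,7S,8S)-6,15-dihydroxygermacra-1(10),4,11(13)-trien-12,8-olide; 40 (2E)-2-(acetoxymethyl)but-2-enoic acid
Product: 42 (1(10)E,4Z,6R,7S,8S)-15-{[(2E)-2-(acetoxymethyl)but-2-enoyl]oxy}-6-hydroxygermacra-1(10),4,11(13)-trien-12,8-olide (CNP0184624.1), via acid chloride 41 (not isolated)
Conditions: 40, (COCl)2, DMF (cat.), CH2Cl2, 0 °C → rt, concentrate; then 34, 2,4,6-collidine, CH2Cl2, −40 → 0 °C
Reagents that add atoms: none
Why: Acylation with the acid chloride under a non-nucleophilic base should take place at the accessible primary allylic O15 and not at the secondary O6 hydroxyl, which is flanked by C7 and the (Z)-alkene, with the acyl alkene geometry retained.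

**Compound list**
1 | prop-2-yn-1-ol | C#CCO | starting material
2 | 5-bromopent-2-yne | CC#CCCBr | starting material
3 | pent-3-yn-1-ylmagnesium bromide | CC#CCC[Mg]Br | intermediate (not isolated)
4 | bromomagnesium (2Z)-3-(bromomagnesio)-2-(pent-3-yn-1-yl)prop-2-en-1-olate | CC#CCC/C(CO[Mg]Br)=C/[Mg]Br | intermediate (not isolated)
5 | (2Z)-3-iodo-2-(pent-3-yn-1-yl)prop-2-en-1-ol | CC#CCC/C(CO)=C/I | intermediate
6 | tert-butyl{[(2Z)-3-iodo-2-(pent-3-yn-1-yl)prop-2-en-1-yl]oxy}dimethylsilane | CC#CCC/C(CO[Si](C)(C)C(C)(C)C)=C/I | intermediate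
7 | 3-chloro-2-(chloromethyl)prop-1-ene | C=C(CCl)CCl | starting material
8 | (4-methoxyphenyl)methanol | COc1ccc(CO)cc1 | starting material
9 | 1-({[2-(chloromethyl)prop-2-en-1-yl]oxy}methyl)-4-methoxybenzene | C=C(CCl)COCc1ccc(OC)cc1 | intermediate
10 | (2-{[(4-methoxybenzyl)oxy]methyl}prop-2-en-1-yl)magnesium chloride | C=C(C[Mg]Cl)COCc1ccc(OC)cc1 | intermediate (not isolated)
11 | 3-{[(4-methoxybenzyl)oxy]methyl}but-3-enoic acid | C=C(CC(=O)O)COCc1ccc(OC)cc1 | intermediate
12 | (4R)-4-benzyl-1,3-oxazolidin-2-one | O=C1N[C@H](Cc2ccccc2)CO1 | starting material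
13 | 3-{[(4-methoxybenzyl)oxy]methyl}but-3-enoic pivalic anhydride | C=C(CC(=O)OC(=O)C(C)(C)C)COCc1ccc(OC)cc1 | intermediate (not isolated)
14 | (4R)-4-benzyl-3-(3-{[(4-methoxybenzyl)oxy]methyl}but-3-enoyl)-1,3-oxazolidin-2-one | C=C(CC(=O)N1[C@H](Cc2ccccc2)COC1=O)COCc1ccc(OC)cc1 | intermediate
15 | chloroacetaldehyde | ClCC=O | starting material
16 | (Z)-dibutylboron enolate of 14 (O–B cis to the C11 substituent) | CCCCB(CCCC)O/C(=C\C(=C)COCc1ccc(OC)cc1)N1[C@H](Cc2ccccc2)COC1=O | intermediate (not isolated)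
17 | O8-dibutylboryl aldolate of 18 | O=C(N1[C@H](Cc2ccccc2)COC1=O)[C@H](C(=C)COCc1ccc(OC)cc1)[C@H](CCl)OB(CCCC)CCCC | intermediate (not isolated)
18 | (4R)-4-benzyl-3-[(2R,3R)-4-chloro-3-hydroxy-2-{3-[(4-methoxybenzyl)oxy]prop-1-en-2-yl}butanoyl]-1,3-oxazolidin-2-one | O=C(N1[C@H](Cc2ccccc2)COC1=O)[C@H](C(=C)COCc1ccc(OC)cc1)[C@@H](O)CCl | intermediate
19 | (2R,3R)-4-chloro-3-hydroxy-N-methoxy-2-{3-[(4-methoxybenzyl)oxy]prop-1-en-2-yl}-N-methylbutanamide | CON(C)C(=O)[C@H](C(=C)COCc1ccc(OC)cc1)[C@@H](O)CCl | intermediate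
20 | [(1Z)-2-({[tert-butyl(dimethyl)silyl]oxy}methyl)hept-1-en-5-yn-1-yl]lithium | CC#CCC/C(CO[Si](C)(C)C(C)(C)C)=C/[Li] | intermediate (not isolated)
21 | O3-chloromagnesium alkoxide of 19 | CON(C)C(=O)[C@H](C(=C)COCc1ccc(OC)cc1)[C@H](CCl)O[Mg]Cl | intermediate (not isolated)
22 | (2R,3R,5Z)-6-({[tert-butyl(dimethyl)silyl]oxy}methyl)-1-chloro-2-hydroxy-3-{3-[(4-methoxybenzyl)oxy]prop-1-en-2-yl}undec-5-en-9-yn-4-one (germacrane numbering: C6 ketone, 7R, 8R) | CC#CCC/C(CO[Si](C)(C)C(C)(C)C)=C/C(=O)[C@H](C(=C)COCc1ccc(OC)cc1)[C@@H](O)CCl | intermediate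
23 | O8-diethylboryl chelate of 22 | CC#CCC/C(CO[Si](C)(C)C(C)(C)C)=C/C(=O)[C@H](C(=C)COCc1ccc(OC)cc1)[C@H](CCl)OB(CC)CC | intermediate (not isolated)
24 | (2R,3S,4R,5Z)-6-({[tert-butyl(dimethyl)silyl]oxy}methyl)-1-chloro-3-{3-[(4-methoxybenzyl)oxy]prop-1-en-2-yl}undec-5-en-9-yne-2,4-diol (germacrane numbering: 6R,7S,8R; 6-OH and 8-OH syn) | CC#CCC/C(CO[Si](C)(C)C(C)(C)C)=C/[C@@H](O)[C@H](C(=C)COCc1ccc(OC)cc1)[C@@H](O)CCl | intermediate
25 | (4Z,6R,7S,8R)-15-(tert-butyldimethylsilyloxy)-8,9-epoxy-12-(4-methoxybenzyloxy)-9,10-secogermacra-4,11(13)-dien-1(10)-yn-6-ol (acyclic: CH3–C10≡C1–C2H2–C3H2–C4(C15H2OTBS)=C5H–C6H(OH)–C7H[C11(=C13H2)C12H2OPMB]–C8H–C9H2 oxirane) | CC#CCC/C(CO[Si](C)(C)C(C)(C)C)=C/[C@@H](O)[C@H](C(=C)COCc1ccc(OC)cc1)[C@@H]1CO1 | intermediate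
26 | (4Z,6R,7R,8R)-6,15-bis(tert-butyldimethylsilyloxy)-8,9-epoxy-12-(4-methoxybenzyloxy)-9,10-secogermacra-4,11(13)-dien-1(10)-yne (25 with TBS on O6) | CC#CCC/C(CO[Si](C)(C)C(C)(C)C)=C/[C@@H](O[Si](C)(C)C(C)(C)C)[C@H](C(=C)COCc1ccc(OC)cc1)[C@@H]1CO1 | intermediate
27 | oxanickelacycle of divalent nickel (six-membered ring Ni–C1=C10–C9–C8–O8, PBu3 on nickel, fused to the ten-membered ring) | CCCC[P+](CCCC)(CCCC)[Ni-]1O[C@H]2C/C(C)=C1/CC/C(CO[Si](C)(C)C(C)(C)C)=C/[C@@H](O[Si](C)(C)C(C)(C)C)[C@@H]2C(=C)COCc1ccc(OC)cc1 | intermediate (not isolated)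
28 | O8-diethylboryl ether of 29 | CCB(CC)O[C@H]1C/C(C)=C/CC/C(CO[Si](C)(C)C(C)(C)C)=C/[C@@H](O[Si](C)(C)C(C)(C)C)[C@@H]1C(=C)COCc1ccc(OC)cc1 | intermediate (not isolated)
29 | (1(10)E,4Z,6R,7R,8S)-6,15-bis(tert-butyldimethylsilyloxy)-12-(4-methoxybenzyloxy)germacra-1(10),4,11(13)-trien-8-ol | O[C@H]1C/C(C)=C/CC/C(CO[Si](C)(C)C(C)(C)C)=C/[C@@H](O[Si](C)(C)C(C)(C)C)[C@@H]1C(=C)COCc1ccc(OC)cc1 | intermediate
30 | (1(10)E,4Z,6R,7R,8S)-6,15-bis(tert-butyldimethylsilyloxy)germacra-1(10),4,11(13)-triene-8,12-diol | O[C@H]1C/C(C)=C/CC/C(CO[Si](C)(C)C(C)(C)C)=C/[C@@H](O[Si](C)(C)C(C)(C)C)[C@@H]1C(=C)CO | intermediate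
31 | (1(10)E,4Z,6R,7R,8S)-6,15-bis(tert-butyldimethylsilyloxy)-8-hydroxygermacra-1(10),4,11(13)-trien-12-al | O[C@H]1C/C(C)=C/CC/C(CO[Si](C)(C)C(C)(C)C)=C/[C@@H](O[Si](C)(C)C(C)(C)C)[C@@H]1C(=C)C=O | intermediate (not isolated)
32 | 12-hydroxy-8,12-epoxy lactol of 31 (both C12 epimers) | C=C1C(O)O[C@H]2C/C(C)=C/CC/C(CO[Si](C)(C)C(C)(C)C)=C/[C@@H](O[Si](C)(C)C(C)(C)C)[C@H]12 | intermediate (not isolated)
33 | (1(10)E,4Z,6R,7R,8S)-6,15-bis(tert-butyldimethylsilyloxy)germacra-1(10),4,11(13)-trien-12,8-olide | C=C1C(=O)O[C@H]2C/C(C)=C/CC/C(CO[Si](C)(C)C(C)(C)C)=C/[C@@H](O[Si](C)(C)C(C)(C)C)[C@H]12 | intermediate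
34 | (1(10)E,4Z,6R,7S,8S)-6,15-dihydroxygermacra-1(10),4,11(13)-trien-12,8-olide | C=C1C(=O)O[C@H]2C/C(C)=C/CC/C(CO)=C/[C@@H](O)[C@H]12 | intermediate
35 | tert-butyl prop-2-enoate | C=CC(=O)OC(C)(C)C | starting material
36 | acetaldehyde | CC=O | starting material
37 | tert-butyl 3-hydroxy-2-methylidenebutanoate (racemic) | CC(O)C(=C)C(=O)OC(C)(C)C | intermediate
38 | tert-butyl 3-acetoxy-2-methylidenebutanoate (racemic) | CC(OC(C)=O)C(=C)C(=O)OC(C)(C)C | intermediate
39 | tert-butyl (2E)-2-(acetoxymethyl)but-2-enoate | C/C=C(\COC(C)=O)C(=O)OC(C)(C)C | intermediate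
40 | (2E)-2-(acetoxymethyl)but-2-enoic acid | C/C=C(\COC(C)=O)C(=O)O | intermediate
41 | (2E)-2-(acetoxymethyl)but-2-enoyl chloride | C/C=C(\COC(C)=O)C(=O)Cl | intermediate (not isolated)
42 | (1(10)E,4Z,6R,7S,8S)-15-{[(2E)-2-(acetoxymethyl)but-2-enoyl]oxy}-6-hydroxygermacra-1(10),4,11(13)-trien-12,8-olide (CNP0184624.1) | C=C1C(=O)O[C@H]2C/C(C)=C/CC/C(COC(=O)/C(=C/C)COC(C)=O)=C/[C@@H](O)[C@H]12 | target

**Step count**
Total: 20 steps. Longest linear sequence: 14 steps (steps 3–15 and 20, from 7 and 8 to 42).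

**Steps most likely to fail**

1. Step 12. What may go wrong: coupling between two molecules (oligomerisation), closure in the exo mode to a nine-membered ring with an exocyclic ethylidene, or nickel-induced isomerisation of the epoxide, each in competition with the ten-membered closure.
Fallback (known reactions only): the ring is closed at C1–C2 by a B-alkyl Suzuki–Miyaura macrocyclisation, after C9–C10 has been made by acetylide opening of the epoxide and the C1(10) alkene by zirconium-catalysed methylalumination. It sets out from 1 and 19 and comes back to the route at 29. Vinylmagnesium bromide is added to 1 under the conditions of step 1 and the alkenylmagnesium is iodinated to give (2Z)-2-(iodomethylidene)but-3-en-1-ol F1, which is silylated to TBS ether F2. Iodine–lithium exchange and addition to 19 as in step 8 give dienone F3. The operations of steps 9, 10 and 11 then give syn-diol F4, epoxy alcohol F5 and bis-silyl epoxide F6. Lithium acetylide with BF3·OEt2 (THF, −78 °C) opens F6 at C9 to give homopropargylic alcohol F7. AlMe3 with catalytic Cp2ZrCl2 followed by iodine gives (E)-alkenyl iodide F8, with methyl on C10 and iodine on C1. 9-BBN should hydroborate the monosubstituted vinyl terminus ahead of the hindered C11 methylidene and bind O8, giving alkylborane F9. Pd(dppf)Cl2 with AsPh3 and Cs2CO3 in DMF/THF/water at high dilution then joins C2 to C1 with retention of the alkene geometry and gives 29 after work-up.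

2. Step 8. What may go wrong: the alkenyllithium acts as a base (proton transfer at C7, β-elimination of the C8 alkoxide or its closure onto C9) instead of adding to the amide.
Fallback: the C5–C6 bond is made under non-basic conditions by a Nozaki–Hiyama–Kishi reaction. It sets out from 19 (with 6) and comes back at 22. TESCl/imidazole converts 19 into TES ether F10, and DIBAL-H at −78 °C gives aldehyde F11. CrCl2 with catalytic NiCl2 in DMSO couples F11 with 6 to give allylic alcohol F12 as a mixture at C6. Dess–Martin periodinane gives TES enone F13, and HF·pyridine/pyridine removes the TES group to give 22.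

3. Step 20. What may go wrong: acylation also at O6, or base-induced migration of the lactone to O6 during handling of the free diol.
Fallback: the two hydroxyls are unmasked one at a time. It sets out from 33 and comes back at 42. Brief exposure to HF·pyridine/pyridine at −20 °C should cleave only the primary allylic silyl ether and give 15-alcohol F14. Acylation with 41 and 2,4,6-collidine gives ester F15, and HF·pyridine/pyridine at rt then frees O6 to give 42.

**Further compounds**
F1 | step 12 | (2Z)-2-(iodomethylidene)but-3-en-1-ol | C=C/C(CO)=C/I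
F2 | step 12 | tert-butyl{[(2Z)-2-(iodomethylidene)but-3-en-1-yl]oxy}dimethylsilane | C=C/C(CO[Si](C)(C)C(C)(C)C)=C/I
F3 | step 12 | dienone, analogue of 22 with vinyl (C3=C2) in place of the pentynyl chain (7R,8R) | C=C/C(CO[Si](C)(C)C(C)(C)C)=C/C(=O)[C@H](C(=C)COCc1ccc(OC)cc1)[C@@H](O)CCl
F4 | step 12 | syn-diol, vinyl analogue of 24 (6R,7S,8R) | C=C/C(CO[Si](C)(C)C(C)(C)C)=C/[C@@H](O)[C@H](C(=C)COCc1ccc(OC)cc1)[C@@H](O)CCl
F5 | step 12 | epoxy alcohol, vinyl analogue of 25 (6R,7S,8R) | C=C/C(CO[Si](C)(C)C(C)(C)C)=C/[C@@H](O)[C@H](C(=C)COCc1ccc(OC)cc1)[C@@H]1CO1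
F6 | step 12 | bis-silyl epoxide, vinyl analogue of 26 (6R,7R,8R) | C=C/C(CO[Si](C)(C)C(C)(C)C)=C/[C@@H](O[Si](C)(C)C(C)(C)C)[C@H](C(=C)COCc1ccc(OC)cc1)[C@@H]1CO1
F7 | step 12 | homopropargylic alcohol (C8–OH, C9H2–C10≡C1H; 6R,7R,8S) | C=C/C(CO[Si](C)(C)C(C)(C)C)=C/[C@@H](O[Si](C)(C)C(C)(C)C)[C@H](C(=C)COCc1ccc(OC)cc1)[C@@H](O)CC#C
F8 | step 12 | (E)-alkenyl iodide (C10 methyl, C1 iodide; 6R,7R,8S) | C=C/C(CO[Si](C)(C)C(C)(C)C)=C/[C@@H](O[Si](C)(C)C(C)(C)C)[C@H](C(=C)COCc1ccc(OC)cc1)[C@@H](O)C/C(C)=C/I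
F9 | step 12 | C2-(9-borabicyclo[3.3.1]nonan-9-yl) alkylborane of F8, O8 bound to a second 9-BBN unit | B1(CC/C(CO[Si](C)(C)C(C)(C)C)=C/[C@@H](O[Si](C)(C)C(C)(C)C)[C@H](C(=C)COCc2ccc(OC)cc2)[C@@H](OB2C3CCCC2CCC3)C/C(C)=C/I)C2CCCC1CCC2
F10 | step 8 | (2R,3R)-4-chloro-N-methoxy-2-{3-[(4-methoxybenzyl)oxy]prop-1-en-2-yl}-N-methyl-3-(triethylsilyloxy)butanamide | CON(C)C(=O)[C@H](C(=C)COCc1ccc(OC)cc1)[C@H](CCl)O[Si](CC)(CC)CC
F11 | step 8 | (2R,3R)-4-chloro-2-{3-[(4-methoxybenzyl)oxy]prop-1-en-2-yl}-3-(triethylsilyloxy)butanal | O=C[C@H](C(=C)COCc1ccc(OC)cc1)[C@H](CCl)O[Si](CC)(CC)CC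
F12 | step 8 | allylic alcohol, C6 epimers, O8-TES (7S,8R) | CC#CCC/C(CO[Si](C)(C)C(C)(C)C)=C/C(O)[C@H](C(=C)COCc1ccc(OC)cc1)[C@H](CCl)O[Si](CC)(CC)CC
F13 | step 8 | O8-triethylsilyl ether of 22 | CC#CCC/C(CO[Si](C)(C)C(C)(C)C)=C/C(=O)[C@H](C(=C)COCc1ccc(OC)cc1)[C@H](CCl)O[Si](CC)(CC)CC
F14 | step 20 | (1(10)E,4Z,6R,7R,8S)-6-(tert-butyldimethylsilyloxy)-15-hydroxygermacra-1(10),4,11(13)-trien-12,8-olide | C=C1C(=O)O[C@H]2C/C(C)=C/CC/C(CO)=C/[C@@H](O[Si](C)(C)C(C)(C)C)[C@H]12
F15 | step 20 | O6-tert-butyldimethylsilyl ether of 42 | C=C1C(=O)O[C@H]2C/C(C)=C/CC/C(COC(=O)/C(=C/C)COC(C)=O)=C/[C@@H](O[Si](C)(C)C(C)(C)C)[C@H]12
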